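**Retrosynth­etic overview**

1. The last disconnection is the C4′–C4a′ bond of the pyranone ring of the 7‑oxygenated 2H‑chromen‑2‑one, para to the C7′ ether oxygen. Opening it gives the aryl propiolate 18 of a resorcinol mono‑ether, so the pyranone ring is the only ring built and it is built last.
2. 18 goes back to phenol 16 and propiolic acid. The C11–O–aryl bond goes back to the primary C11 alcohol 7 and resorcinol monobenzoate (Mitsunobu).
3. Alcohol 7 comes from andrographolide by two C=C scissions, C12=C13 with KMnO4 and then C11=C12 of a silyl enol ether with ozone, while the 3,19‑diol is held as an acetonide.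
4. With the ether in place the acetonide is removed, C19 is deoxygenated through its tosylate and the C3 hydroxyl is isovalerylated.
5. Rings A and B and the stereocentres C3, C5, C9 and C10 are carried unchanged from andrographolide; no stereocentre is set in the route.

Key step: step 12

Remark on numbering: the labdane numbering of andrographolide is kept throughout (C17 is the exocyclic methylene carbon, C19 the oxygenated carbon on C4, C11 the carbon that becomes the OCH2 group); primed locants belong to the coumarin.
Assumption 1: resorcinol is brought in as its commercial monobenzoate, so that the second phenol stays masked while C19 and C3 are adjusted.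
Assumption 2: permanganate is taken to attack the electron‑poor conjugated C12=C13 alkene faster than the isolated C8=C17 alkene.

**Route**

Step 1
Reactants: 1 andrographolide
Product: 2 3,19‑O‑isopropylidene‑andrographolide (C3 and C19 oxygens in a 2,2‑dimethyl‑1,3‑dioxane; C14 hydroxyl free)
Conditions: 2,2‑dimethoxypropane, PPTS (cat.), toluene/DMSO, 80 °C
Reagents that add atoms: 2,2‑dimethoxypropane, COC(C)(C)OC
Why: Acid‑catalysed transacetalisation should engage only the 1,3‑related C3 and C19 hydroxyls in a six‑membered isopropylidene acetal and leave the allylic C14 hydroxyl untouched.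

Step 2
Reactants: 2 3,19‑O‑isopropylidene‑andrographolide
Product: 3 acetonide C12 aldehyde (C9–CH2–CHO side chain; C8=C17 methylene kept)
Conditions: KMnO4, THF, −10 °C → 0 °C
Reagents that add atoms: potassium permanganate (KMnO4), [K+].[O-][Mn](=O)(=O)=O
Why: Permanganate oxidative cleavage of an alkene should take place at the electron‑poor alkylidene‑lactone double bond through a cyclic manganate ester that collapses to the C12 aldehyde and the keto‑lactone fragment, the isolated 1,1‑disubstituted C8=C17 alkene reacting more slowly.

Step 3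
Reactants: 3 acetonide C12 aldehyde
Product: 4 tert‑butyldimethylsilyl enol ether of 3 (C11=C12–OSi, E/Z mixture, both isomers usable)
Conditions: TBSOTf, Et3N, CH2Cl2, 0 °C
Reagents that add atoms: tert‑butyldimethylsilyl trifluoromethanesulfonate, CC(C)(C)[Si](C)(C)OS(=O)(=O)C(F)(F)F
Why: Soft enolisation of an aldehyde (silyl triflate activation, amine deprotonation at C11, the only α‑position) should give the silyl enol ether without touching C9 or the acetonide.

Step 4
Reactants: 4 tert‑butyldimethylsilyl enol ether
Product: 7 acetonide C11 alcohol (C9–CH2OH; ent‑drimane skeleton), via methoxy hydroperoxide 5 (not isolated), via C11 aldehyde 6 (not isolated)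
Conditions: O3 (1.0 equiv, Sudan red 7B end‑point), CH2Cl2/MeOH, −78 °C; then NaBH4, −78 °C → 0 °C
Reagents that add atoms: ozone, [O-][O+]=O
Why: Ozonolysis should be selective for the electron‑rich enol ether over the C8=C17 methylene, the Criegee fragmentation giving silyl formate and a C11 carbonyl oxide that methanol traps, and the borohydride work‑up reduces the peroxide through the aldehyde to the alcohol at low temperature without base, so C9 keeps its configuration.

Step 5
Reactants: 7 acetonide C11 alcohol; 8 3‑hydroxyphenyl benzoate (resorcinol monobenzoate)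
Product: 9 3‑(C11‑yloxy)phenyl benzoate of the acetonide (aryl alkyl ether at C11)
Conditions: PPh3, DIAD, toluene, 0 °C → 50 °C
Reagents that add atoms: 3‑hydroxyphenyl benzoate (8), O=C(Oc1cccc(O)c1)c1ccccc1
Why: Mitsunobu etherification should proceed by displacement of the primary C11 alkoxyphosphonium ion by the phenoxide (pKa about 9), with the benzoate masking the second phenol and no stereocentre involved at C11.

Step 6
Reactants: 9 aryl ether acetonide
Product: 10 3,19‑diol aryl ether (benzoate kept)
Conditions: AcOH/H2O (7:3), rt
Reagents that add atoms: none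
Why: Mild acid‑catalysed acetal hydrolysis should free the diol while the aryl benzoate, the aryl ether and the exocyclic alkene tolerate aqueous acetic acid at room temperature.

Step 7
Reactants: 10 3,19‑diol aryl ether
Product: 11 19‑O‑tosylate (C3 hydroxyl free)
Conditions: TsCl (1.2 equiv), pyridine, 0 °C → rt
Reagents that add atoms: p‑toluenesulfonyl chloride, Cc1ccc(cc1)S(=O)(=O)Cl
Why: Selective sulfonylation should occur at the primary C19 hydroxyl because the secondary C3 hydroxyl next to the quaternary C4 reacts far more slowly.

Step 8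
Reactants: 11 19‑O‑tosylate
Product: 13 C3 alcohol with 4,4‑dimethyl group (19‑deoxy compound), via C19 iodide 12 (not isolated)
Conditions: NaI, Zn dust, HMPA, 110 °C
Reagents that add atoms: none
Why: Reductive deoxygenation of a hindered primary sulfonate should proceed by Finkelstein displacement to the iodide and zinc reduction of the C–I bond under neutral conditions, which avoids oxetane formation or fragmentation of the 1,3‑hydroxy sulfonate and makes C4 non‑stereogenic.

Step 9
Reactants: 13 C3 alcohol; 14 isovaleryl chloride
Product: 15 C3 isovalerate (aryl benzoate kept)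
Conditions: pyridine, DMAP (cat.), CH2Cl2, 0 °C → rt
Reagents that add atoms: isovaleryl chloride (14), CC(C)CC(=O)Cl
Why: DMAP‑catalysed acylation of the equatorial secondary alcohol with an acid chloride should give the ester with retention at C3, since the C3–O bond is not broken.

Step 10
Reactants: 15 C3 isovalerate aryl benzoate
Product: 16 3‑(C11‑yloxy)phenol carrying the C3 isovalerate
Conditions: K2CO3 (0.3 equiv), MeOH/THF, 0 °C
Reagents that add atoms: none
Why: Chemoselective transesterification should cleave only the aryl benzoate, whose phenoxide is a good leaving group, while the hindered secondary alkyl isovalerate is inert at 0 °C.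

Step 11
Reactants: 16 phenol; 17 propiolic acid
Product: 18 3‑(C11‑yloxy)phenyl propiolate carrying the C3 isovalerate
Conditions: DCC, DMAP (2 mol %), CH2Cl2, 0 °C
Reagents that add atoms: propiolic acid (17), C#CC(=O)O
Why: Carbodiimide (Steglich‑type) esterification should acylate the only free hydroxyl, the phenol, under neutral conditions at low temperature, which limits polymerisation of the ynoate.

Step 12
Reactants: 18 aryl propiolate
Product: 19 target CNP0295317.1
Conditions: [(t‑Bu)2(2‑biphenylyl)P]Au(NCMe)SbF6 (5 mol %), CH2Cl2, rt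
Reagents that add atoms: none
Why: The cationic monovalent gold centre binds the electron‑poor alkyne of 18 as a π‑acid, and the arene carbon para to the ether oxygen (ortho to the ester oxygen) attacks the terminal alkyne carbon anti to gold in a Friedel–Crafts‑type step, giving a vinyl‑gold arenium ion that rearomatises by proton loss and is released by protodeauration. The closest known reaction type is the gold‑catalysed intramolecular hydroarylation of aryl alkynoates to coumarins. The pyranone ring is closed in the 6‑endo‑dig mode, and the new C4′–C4a′ bond is the only skeletal bond formed. No stereocentre is created, and the four existing ones (C3, C5, C9, C10) are remote from the reacting atoms. The step needs site selectivity between the two arene positions ortho to the ester oxygen; the position para to the alkoxy group should win because it is the more activated and is flanked only by hydrogen, whereas the position between the two oxygens is shielded by the bulky terpenylmethoxy group. It also needs the alkyne to react in preference to the C8=C17 alkene, which the alkynophilic catalyst, the absence of added Brønsted acid and room temperature should secure.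

**Compound list**

1 | andrographolide | C=C1CC[C@@H]2[C@](C)(CO)[C@H](O)CC[C@@]2(C)[C@@H]1C/C=C3/C(=O)OC[C@H]3O | starting material
2 | 3,19‑O‑isopropylidene‑andrographolide | C=C1CC[C@@H]2[C@]3(C)COC(C)(C)O[C@@H]3CC[C@@]2(C)[C@@H]1C/C=C4/C(=O)OC[C@H]4O | intermediate
3 | acetonide C12 aldehyde (3,19‑O‑isopropylidene‑13,14,15,16‑tetranor‑ent‑labd‑8(17)‑en‑12‑al) | C=C1CC[C@@H]2[C@]3(C)COC(C)(C)O[C@@H]3CC[C@@]2(C)[C@@H]1CC=O | intermediate
4 | tert‑butyldimethylsilyl enol ether of 3 (C11=C12, E/Z mixture) | C=C1CC[C@@H]2[C@]3(C)COC(C)(C)O[C@@H]3CC[C@@]2(C)[C@@H]1C=CO[Si](C)(C)C(C)(C)C | intermediate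
5 | C11 methoxy hydroperoxide (epimers at C11, not isolated) | C=C1CC[C@@H]2[C@]3(C)COC(C)(C)O[C@@H]3CC[C@@]2(C)[C@@H]1C(OC)OO | intermediate
6 | acetonide C11 aldehyde (not isolated) | C=C1CC[C@@H]2[C@]3(C)COC(C)(C)O[C@@H]3CC[C@@]2(C)[C@@H]1C=O | intermediate
7 | acetonide C11 alcohol | C=C1CC[C@@H]2[C@]3(C)COC(C)(C)O[C@@H]3CC[C@@]2(C)[C@@H]1CO | intermediate
8 | 3‑hydroxyphenyl benzoate (resorcinol monobenzoate) | O=C(Oc1cccc(O)c1)c1ccccc1 | starting material
9 | 3‑(C11‑yloxy)phenyl benzoate, 3,19‑acetonide | C=C1CC[C@@H]2[C@]3(C)COC(C)(C)O[C@@H]3CC[C@@]2(C)[C@@H]1COc1cccc(OC(=O)c2ccccc2)c1 | intermediate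
10 | 3‑(C11‑yloxy)phenyl benzoate, 3,19‑diol | C=C1CC[C@@H]2[C@](C)(CO)[C@H](O)CC[C@@]2(C)[C@@H]1COc1cccc(OC(=O)c2ccccc2)c1 | intermediate
11 | 19‑O‑tosylate of 10 | C=C1CC[C@@H]2[C@](C)(COS(=O)(=O)c3ccc(C)cc3)[C@H](O)CC[C@@]2(C)[C@@H]1COc1cccc(OC(=O)c2ccccc2)c1 | intermediate
12 | C19 iodide (not isolated) | C=C1CC[C@@H]2[C@](C)(CI)[C@H](O)CC[C@@]2(C)[C@@H]1COc1cccc(OC(=O)c2ccccc2)c1 | intermediate
13 | 19‑deoxy C3 alcohol (4,4‑dimethyl), aryl benzoate | C=C1CC[C@@H]2C(C)(C)[C@H](O)CC[C@@]2(C)[C@@H]1COc1cccc(OC(=O)c2ccccc2)c1 | intermediate
14 | isovaleryl chloride | CC(C)CC(=O)Cl | starting material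
15 | C3 isovalerate, aryl benzoate | C=C1CC[C@@H]2C(C)(C)[C@H](OC(=O)CC(C)C)CC[C@@]2(C)[C@@H]1COc1cccc(OC(=O)c2ccccc2)c1 | intermediate
16 | 3‑(C11‑yloxy)phenol with C3 isovalerate | C=C1CC[C@@H]2C(C)(C)[C@H](OC(=O)CC(C)C)CC[C@@]2(C)[C@@H]1COc1cccc(O)c1 | intermediate
17 | propiolic acid | C#CC(=O)O | starting material
18 | 3‑(C11‑yloxy)phenyl propiolate with C3 isovalerate | C=C1CC[C@@H]2C(C)(C)[C@H](OC(=O)CC(C)C)CC[C@@]2(C)[C@@H]1COc1cccc(OC(=O)C#C)c1 | intermediate
19 | CNP0295317.1 (7‑(C11‑yloxy)coumarin with C3 isovalerate) | C=C1CC[C@@H]2C(C)(C)[C@H](OC(=O)CC(C)C)CC[C@@]2(C)[C@@H]1COc1ccc2ccc(=O)oc2c1 | target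

**Step count**

Total: 12 steps. Longest linear sequence: 12 steps (1 → 19).

**Steps most likely to fail**

Step 12. The closure may go in part to the arene carbon between the two oxygens, giving the 5‑alkoxy isomer, or acid formed during protodeauration may move the exocyclic alkene into the ring. The fallback sets out from phenol 16 and closes the pyranone at the lactone oxygen instead. Magnesium‑mediated ortho‑formylation (MgCl2, Et3N, paraformaldehyde, MeCN, reflux) should give the 2‑hydroxy‑4‑alkoxybenzaldehyde F1. Wittig olefination with Ph3P=CHCO2Et should give the ethyl (E)‑2‑hydroxycinnamate F2, which on heating in N,N‑diethylaniline should isomerise and lactonise with loss of ethanol. The fallback comes back to the route at 19.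

Step 4. Ozone may go on to attack the C8=C17 methylene once the enol ether is used up, or C9 may epimerise or the alkene may move into conjugation while the C11 aldehyde is still unreduced. The fallback sets out from aldehyde 3 and avoids ozone. Condensation with piperidine (4 Å sieves, toluene) should give the piperidine enamine F3. Sensitised photo‑oxygenation (O2, tetraphenylporphyrin, hν, CH2Cl2, −78 °C) should add singlet oxygen to the enamine far faster than to the methylene, giving the amino‑dioxetane F4, which fragments to N‑formylpiperidine and the aldehyde. The fallback comes back to the route at aldehyde 6, which is reduced with NaBH4 to 7 as in step 4.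

Step 5. Displacement at the hindered C11 alkoxyphosphonium ion may be slow, so that loss of the allylic C9 hydrogen to a diene, or benzoyl transfer between phenoxides, takes over. The fallback sets out from alcohol 7 and forms the aryl–oxygen bond instead of the alkyl–oxygen bond. 3‑Bromophenol (commercial) is silylated (TIPSCl, imidazole, DMF) to (3‑bromophenoxy)triisopropylsilane F5. Palladium‑catalysed C–O cross‑coupling of 7 with F5 ([Pd(allyl)Cl]2, RockPhos, Cs2CO3, toluene, 90 °C) should give the triisopropylsilyl aryl ether F6. TBAF (THF, 0 °C) should release the phenol F7, and benzoylation (BzCl, Et3N, CH2Cl2) comes back to the route at 9.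

**Further compounds**

F1 | step 12 | 2‑hydroxy‑4‑(C11‑yloxy)benzaldehyde with C3 isovalerate | C=C1CC[C@@H]2C(C)(C)[C@H](OC(=O)CC(C)C)CC[C@@]2(C)[C@@H]1COc1ccc(C=O)c(O)c1
F2 | step 12 | ethyl (E)‑3‑[2‑hydroxy‑4‑(C11‑yloxy)phenyl]acrylate with C3 isovalerate | C=C1CC[C@@H]2C(C)(C)[C@H](OC(=O)CC(C)C)CC[C@@]2(C)[C@@H]1COc1ccc(/C=C/C(=O)OCC)c(O)c1
F3 | step 4 | piperidine enamine of aldehyde 3 (E) | C=C1CC[C@@H]2[C@]3(C)COC(C)(C)O[C@@H]3CC[C@@]2(C)[C@@H]1/C=C/N1CCCCC1
F4 | step 4 | 3‑piperidino‑1,2‑dioxetane from F3 | C=C1CC[C@@H]2[C@]3(C)COC(C)(C)O[C@@H]3CC[C@@]2(C)[C@@H]1C1OOC1N1CCCCC1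
F5 | step 5 | (3‑bromophenoxy)triisopropylsilane | CC(C)[Si](Oc1cccc(Br)c1)(C(C)C)C(C)C
F6 | step 5 | triisopropylsilyl ether of the 3‑(C11‑yloxy)phenol acetonide | C=C1CC[C@@H]2[C@]3(C)COC(C)(C)O[C@@H]3CC[C@@]2(C)[C@@H]1COc1cccc(O[Si](C(C)C)(C(C)C)C(C)C)c1
F7 | step 5 | 3‑(C11‑yloxy)phenol acetonide | C=C1CC[C@@H]2[C@]3(C)COC(C)(C)O[C@@H]3CC[C@@]2(C)[C@@H]1COc1cccc(O)c1
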